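**Retrosynthetic overview**

1. The target comes from its N-Boc derivative by acidolysis. The pyranone ring is cut through O1–C2, C3–C4 and C4–C4a to an ortho-iodophenol, carbon monoxide and phenylacetylene.
2. The plan rests on C8 of ring A, the carbon that carries the piperidine: it lies between C7–OH and C8a–O1. Ring A is therefore a 2-substituted 5-methoxyresorcinol with two equivalent hydroxyls and two equivalent C–H positions next to the methoxy group, so one iodine gives one iodophenol and one flavone.
3. The iodophenol comes from the N-Boc 2-arylpiperidine, and that from an N-sulfinyl 2-arylpiperidine with both phenols as MOM ethers. The piperidine N1–C6 bond is made by 6-exo displacement of a primary chloride.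
4. The aryl–C2 bond and the only stereocenter come from addition of an aryl magnesium reagent (MOM-directed lithiation of 5-methoxyresorcinol bis-MOM ether) to the (R)-tert-butanesulfinyl imine of 5-chloropentanal.
5. Ring order: ring A is bought, the piperidine ring is closed second and the pyranone ring last; the phenyl ring arrives with the alkyne.

Key step: step 9

Assumption: the aryl magnesium addition in step 4 is taken to follow the magnesium-chelated six-membered chair model, under which the (R)-sulfinyl group leads to the R configuration at the new carbon; the target is isolated as its free base.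

**Route**

Step 1
Reactants: 1 5-methoxyresorcinol
Product: 2 1-methoxy-3,5-bis(methoxymethoxy)benzene
Conditions: MOMCl (2.5 equiv), i-Pr2NEt (3 equiv), CH2Cl2, 0 °C → rt
Reagents that add atoms: chloromethyl methyl ether (MOMCl), COCCl
Why: O-alkylation of both phenols by the reactive α-chloro ether (Williamson-type etherification) installs the two acetal groups that direct the later ortho-lithiation and that fall off in the same acid step as the sulfinyl group.

Step 2
Reactants: 3 5-chloropentan-1-ol
Product: 4 5-chloropentanal
Conditions: TEMPO (2,2,6,6-tetramethylpiperidin-1-oxyl, 1 mol%), KBr (10 mol%), NaOCl (1.1 equiv), NaHCO3, CH2Cl2/H2O, 0 °C; used as dried CH2Cl2 solution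
Reagents that add atoms: none
Why: The oxoammonium-mediated (Anelli) oxidation of a primary alcohol stops at the aldehyde in the two-phase medium and does not touch the primary chloride.

Step 3
Reactants: 4 5-chloropentanal; 5 (R)-2-methylpropane-2-sulfinamide
Product: 6 (R,E)-N-(5-chloropentylidene)-2-methylpropane-2-sulfinamide
Conditions: CuSO4 (anhydrous, 2 equiv), CH2Cl2, rt
Reagents that add atoms: none
Why: Dehydrative condensation of the sulfinamide with an unhindered aldehyde gives the E-configured N-sulfinyl aldimine, and the sulfur stereocenter is that of the purchased (R)-auxiliary.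

Step 4
Reactants: 2 1-methoxy-3,5-bis(methoxymethoxy)benzene; 6 (R,E)-N-(5-chloropentylidene)-2-methylpropane-2-sulfinamide
Product: 9 (R)-N-[(1R)-5-chloro-1-[4-methoxy-2,6-bis(methoxymethoxy)phenyl]pentyl]-2-methylpropane-2-sulfinamide, via aryllithium 7 (not isolated), via arylmagnesium bromide 8 (not isolated)
Conditions: 2 (1.3 equiv), n-BuLi (1.25 equiv), THF, 0 °C; MgBr2·OEt2 (1.4 equiv), 0 °C; then 6 in CH2Cl2, −78 → 0 °C; H2O quench
Reagents that add atoms: none
Why: Directed ortho-metalation takes place at the one position flanked by two MOM-oxy groups, and after lithium–magnesium exchange the less basic aryl Grignard reagent adds 1,2 to the sulfinyl aldimine through a chair transition state with the sulfinyl oxygen on magnesium and the tert-butyl group and chloroalkyl chain equatorial, which should place the aryl group so that the new carbon is R; a minor diastereomer should be removable by chromatography here.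

Step 5
Reactants: 9 (R)-N-[(1R)-5-chloro-1-[4-methoxy-2,6-bis(methoxymethoxy)phenyl]pentyl]-2-methylpropane-2-sulfinamide
Product: 10 (2R)-1-[(R)-tert-butylsulfinyl]-2-[4-methoxy-2,6-bis(methoxymethoxy)phenyl]piperidine
Conditions: KOtBu (1.3 equiv), THF, 0 °C → rt
Reagents that add atoms: none
Why: The deprotonated sulfinamide nitrogen displaces the primary chloride in an intramolecular SN2 reaction (6-exo-tet), which closes the piperidine ring without touching the stereocenter.

Step 6
Reactants: 10 (2R)-1-[(R)-tert-butylsulfinyl]-2-[4-methoxy-2,6-bis(methoxymethoxy)phenyl]piperidine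
Product: 11 (R)-5-methoxy-2-(piperidin-2-yl)benzene-1,3-diol hydrochloride
Conditions: HCl (1.25 M in MeOH, 10 equiv), 0 °C → rt; evaporate, triturate with Et2O
Reagents that add atoms: hydrogen chloride, Cl
Why: Acid methanolysis cleaves the N–S bond and both MOM acetals (transacetalization to dimethoxymethane) in one operation, and the low temperature with the amine held as its ammonium salt should keep the benzylic C–N bond from ionizing.

Step 7
Reactants: 11 (R)-5-methoxy-2-(piperidin-2-yl)benzene-1,3-diol hydrochloride
Product: 12 tert-butyl (R)-2-(2,6-dihydroxy-4-methoxyphenyl)piperidine-1-carboxylate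
Conditions: Boc2O (1.1 equiv), NaHCO3 (3 equiv), THF/H2O, 0 °C → rt
Reagents that add atoms: di-tert-butyl dicarbonate (Boc2O), CC(C)(C)OC(=O)OC(=O)OC(C)(C)C
Why: Carbamate formation under bicarbonate (Schotten–Baumann-type N-acylation) should be selective for the amine, since the phenols are not acylated by Boc2O without an acyl-transfer catalyst.

Step 8
Reactants: 12 tert-butyl (R)-2-(2,6-dihydroxy-4-methoxyphenyl)piperidine-1-carboxylate
Product: 13 tert-butyl (R)-2-(2,6-dihydroxy-3-iodo-4-methoxyphenyl)piperidine-1-carboxylate
Conditions: NIS (1.0 equiv), MeCN, −30 → 0 °C, dark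
Reagents that add atoms: N-iodosuccinimide (NIS), O=C1CCC(=O)N1I
Why: Electrophilic aromatic iodination attacks a ring position that is ortho to one hydroxyl, para to the other and ortho to the methoxy group, and because the two open positions are equivalent by rotation about the aryl–piperidine bond, one equivalent of reagent at low temperature should give a single mono-iodide.

Step 9
Reactants: 13 tert-butyl (R)-2-(2,6-dihydroxy-3-iodo-4-methoxyphenyl)piperidine-1-carboxylate; 14 phenylacetylene; 15 carbon monoxide
Product: 18 tert-butyl (R)-2-(7-hydroxy-5-methoxy-4-oxo-2-phenyl-4H-chromen-8-yl)piperidine-1-carboxylate, via ynone 16 (not isolated), via enaminone 17 (not isolated)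
Conditions: PdCl2(PPh3)2 (5 mol%), 14 (1.5 equiv), Et2NH (10 equiv), DMF, CO (1 atm), 60 °C
Reagents that add atoms: none
Why: PdCl2(PPh3)2 is reduced in the flask to zerovalent palladium, which inserts into the C–I bond of 13; CO insertion gives an aroylpalladium iodide, and coupling with the amine-deprotonated terminal alkyne followed by reductive elimination releases ynone 16, which makes the C4a–C4 and C4–C3 bonds. Diethylamine then adds to the ynone to give enaminone 17, and the hydroxyl ortho to the ketone attacks the amine-bearing carbon and expels diethylamine, which makes the O1–C2 bond and closes the pyranone ring by a 6-endo-trig addition–elimination. The closest known reaction type is the palladium-catalysed carbonylative annulation of 2-iodophenols with terminal alkynes to flavones in a secondary-amine medium (carbonylative Sonogashira coupling followed by cyclization). No stereocenter is formed, and the piperidine C2 center is not at risk because the medium is basic and the nitrogen is a carbamate, so the benzylic C–N bond has no path to ionize. The step needs 6-endo over 5-exo closure (flavone, not aurone), which the enaminone secures by making the future C2 the electrophilic carbon, and carbonylative over direct alkynylation, which the copper-free conditions and the fast CO uptake of an electron-rich arylpalladium should secure. Site selectivity needs no further control, since 13 holds one C–I bond and only the hydroxyl next to it can reach the ynone.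

Step 10
Reactants: 18 tert-butyl (R)-2-(7-hydroxy-5-methoxy-4-oxo-2-phenyl-4H-chromen-8-yl)piperidine-1-carboxylate
Product: 19 7-hydroxy-5-methoxy-2-phenyl-8-[(2R)-piperidin-2-yl]-4H-chromen-4-one
Conditions: TFA/CH2Cl2 (1:4), 0 °C → rt; aq. NaHCO3 to pH 8
Reagents that add atoms: none
Why: Acidolysis of the tert-butyl carbamate (Boc removal) releases 2-methylpropene and CO2, and because ring A of the flavone is deactivated by the C4 carbonyl the benzylic C–N bond should survive brief cold acid with the configuration intact.

**Compound list**

1 | 5-methoxyresorcinol (5-methoxybenzene-1,3-diol) | COc1cc(O)cc(O)c1 | starting material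
2 | 1-methoxy-3,5-bis(methoxymethoxy)benzene | COCOc1cc(OC)cc(OCOC)c1 | intermediate
3 | 5-chloropentan-1-ol | OCCCCCCl | starting material
4 | 5-chloropentanal | O=CCCCCCl | intermediate
5 | (R)-2-methylpropane-2-sulfinamide | CC(C)(C)[S@@](=O)N | starting material
6 | (R,E)-N-(5-chloropentylidene)-2-methylpropane-2-sulfinamide | CC(C)(C)[S@@](=O)/N=C/CCCCCl | intermediate
7 | [4-methoxy-2,6-bis(methoxymethoxy)phenyl]lithium | [Li]c1c(OCOC)cc(OC)cc1OCOC | intermediate (not isolated)
8 | [4-methoxy-2,6-bis(methoxymethoxy)phenyl]magnesium bromide | Br[Mg]c1c(OCOC)cc(OC)cc1OCOC | intermediate (not isolated)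
9 | (R)-N-[(1R)-5-chloro-1-[4-methoxy-2,6-bis(methoxymethoxy)phenyl]pentyl]-2-methylpropane-2-sulfinamide | CC(C)(C)[S@@](=O)N[C@H](CCCCCl)c1c(OCOC)cc(OC)cc1OCOC | intermediate
10 | (2R)-1-[(R)-tert-butylsulfinyl]-2-[4-methoxy-2,6-bis(methoxymethoxy)phenyl]piperidine | CC(C)(C)[S@@](=O)N1CCCC[C@@H]1c1c(OCOC)cc(OC)cc1OCOC | intermediate
11 | (R)-5-methoxy-2-(piperidin-2-yl)benzene-1,3-diol hydrochloride | COc1cc(O)c([C@H]2CCCCN2)c(O)c1.Cl | intermediate
12 | tert-butyl (R)-2-(2,6-dihydroxy-4-methoxyphenyl)piperidine-1-carboxylate | COc1cc(O)c([C@H]2CCCCN2C(=O)OC(C)(C)C)c(O)c1 | intermediate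
13 | tert-butyl (R)-2-(2,6-dihydroxy-3-iodo-4-methoxyphenyl)piperidine-1-carboxylate | COc1cc(O)c([C@H]2CCCCN2C(=O)OC(C)(C)C)c(O)c1I | intermediate
14 | phenylacetylene | C#Cc1ccccc1 | starting material
15 | carbon monoxide | [C-]#[O+] | starting material
16 | tert-butyl (R)-2-[2,6-dihydroxy-4-methoxy-3-(3-phenylprop-2-ynoyl)phenyl]piperidine-1-carboxylate (ynone) | COc1cc(O)c([C@H]2CCCCN2C(=O)OC(C)(C)C)c(O)c1C(=O)C#Cc1ccccc1 | intermediate (not isolated)
17 | tert-butyl (R)-2-[3-[(E)-3-(diethylamino)-3-phenylprop-2-enoyl]-2,6-dihydroxy-4-methoxyphenyl]piperidine-1-carboxylate (enaminone) | COc1cc(O)c([C@H]2CCCCN2C(=O)OC(C)(C)C)c(O)c1C(=O)/C=C(/N(CC)CC)c1ccccc1 | intermediate (not isolated)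
18 | tert-butyl (R)-2-(7-hydroxy-5-methoxy-4-oxo-2-phenyl-4H-chromen-8-yl)piperidine-1-carboxylate | COc1cc(O)c([C@H]2CCCCN2C(=O)OC(C)(C)C)c2oc(-c3ccccc3)cc(=O)c12 | intermediate
19 | 7-hydroxy-5-methoxy-2-phenyl-8-[(2R)-piperidin-2-yl]-4H-chromen-4-one | COc1cc(O)c([C@H]2CCCCN2)c2oc(-c3ccccc3)cc(=O)c12 | target

**Step count and risks**

Total step count: 10. Longest linear sequence: 9 steps (3 → 4 → 6 → 9 → 10 → 11 → 12 → 13 → 18 → 19); the arene branch from 1 joins at step 4.

The three steps most likely to fail:

Step 9. After oxidative addition three paths compete: capture of the aroylpalladium intermediate by diethylamine (amide formation), alkynylation before CO uptake (leading on to a benzofuran), and 5-exo closure of the ynone. The fallback builds the pyranone ring by acylation chemistry and sets out from 13. Stille coupling with tributyl(1-ethoxyvinyl)stannane (Pd(PPh3)4, toluene, 90 °C) should give tert-butyl (R)-2-[3-(1-ethoxyethenyl)-2,6-dihydroxy-4-methoxyphenyl]piperidine-1-carboxylate F1. Brief hydrolysis with dilute aqueous HCl in THF at 0 °C gives the methyl ketone, tert-butyl (R)-2-(3-acetyl-2,6-dihydroxy-4-methoxyphenyl)piperidine-1-carboxylate F2. Its lithium polyanion (LiHMDS, 4.5 equiv, THF, −78 °C) is C-benzoylated with one equivalent of benzoyl chloride (Claisen-type acylation) to the 1,3-diketone, tert-butyl (R)-2-[2,6-dihydroxy-4-methoxy-3-(3-oxo-3-phenylpropanoyl)phenyl]piperidine-1-carboxylate F3. Cyclodehydration with catalytic H2SO4 in AcOH at 50 °C, which also removes the Boc group, followed by neutralization, returns the route at 19.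

Step 4. The hindered aryl metal may deprotonate the aldimine at its α-carbon in place of adding to it, metalation of 2 may stray to a position next to the methoxy group, or the MOM oxygens may occupy the magnesium and open the transition state, which would lower the facial selectivity. The fallback reverses the polarity of the C–C bond formation and sets out from 2. Lithiation as before and a DMF quench should give 4-methoxy-2,6-bis(methoxymethoxy)benzaldehyde F4. Condensation with (S)-2-methylpropane-2-sulfinamide under Ti(OEt)4 in THF gives the non-enolizable aldimine, (S,E)-N-[4-methoxy-2,6-bis(methoxymethoxy)benzylidene]-2-methylpropane-2-sulfinamide F5. The reagent 4-chlorobutylmagnesium bromide F6, made from 1-bromo-4-chlorobutane and magnesium in THF, is added in CH2Cl2 at −48 °C; the same chair model with the aryl group equatorial predicts (S)-N-[(1R)-5-chloro-1-[4-methoxy-2,6-bis(methoxymethoxy)phenyl]pentyl]-2-methylpropane-2-sulfinamide F7. KOtBu in THF closes it to (2R)-1-[(S)-tert-butylsulfinyl]-2-[4-methoxy-2,6-bis(methoxymethoxy)phenyl]piperidine F8, and HCl in methanol as in step 6 returns the route at 11.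

Step 8. A second iodination may run at a rate close to the first on this very electron-rich ring, or the iodinating agent may oxidize the resorcinol. The fallback replaces halogenation by a self-limiting C-formylation and sets out from 12. Magnesium-mediated ortho-formylation (MgCl2, Et3N, paraformaldehyde, MeCN, 70 °C) should stop after one formyl group, because the aldehyde deactivates the ring, and give tert-butyl (R)-2-(3-formyl-2,6-dihydroxy-4-methoxyphenyl)piperidine-1-carboxylate F9. Excess phenylethynylmagnesium bromide in THF at 0 °C adds to the aldehyde to give tert-butyl (2R)-2-[2,6-dihydroxy-3-(1-hydroxy-3-phenylprop-2-yn-1-yl)-4-methoxyphenyl]piperidine-1-carboxylate F10, as both epimers at the carbinol carbon, which is oxidized next. MnO2 in CH2Cl2 oxidizes it to ynone 16, now isolated, so the route is rejoined at 16 without iodide or palladium; diethylamine in ethanol then closes 16 through 17 to 18.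

**Further compounds**

F1 | step 9 | tert-butyl (R)-2-[3-(1-ethoxyethenyl)-2,6-dihydroxy-4-methoxyphenyl]piperidine-1-carboxylate | COc1cc(O)c([C@H]2CCCCN2C(=O)OC(C)(C)C)c(O)c1C(=C)OCC
F2 | step 9 | tert-butyl (R)-2-(3-acetyl-2,6-dihydroxy-4-methoxyphenyl)piperidine-1-carboxylate | COc1cc(O)c([C@H]2CCCCN2C(=O)OC(C)(C)C)c(O)c1C(C)=O
F3 | step 9 | tert-butyl (R)-2-[2,6-dihydroxy-4-methoxy-3-(3-oxo-3-phenylpropanoyl)phenyl]piperidine-1-carboxylate | COc1cc(O)c([C@H]2CCCCN2C(=O)OC(C)(C)C)c(O)c1C(=O)CC(=O)c1ccccc1
F4 | step 4 | 4-methoxy-2,6-bis(methoxymethoxy)benzaldehyde | COCOc1cc(OC)cc(OCOC)c1C=O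
F5 | step 4 | (S,E)-N-[4-methoxy-2,6-bis(methoxymethoxy)benzylidene]-2-methylpropane-2-sulfinamide | CC(C)(C)[S@](=O)/N=C/c1c(OCOC)cc(OC)cc1OCOC
F6 | step 4 | 4-chlorobutylmagnesium bromide | ClCCCC[Mg]Br
F7 | step 4 | (S)-N-[(1R)-5-chloro-1-[4-methoxy-2,6-bis(methoxymethoxy)phenyl]pentyl]-2-methylpropane-2-sulfinamide | CC(C)(C)[S@](=O)N[C@H](CCCCCl)c1c(OCOC)cc(OC)cc1OCOC
F8 | step 4 | (2R)-1-[(S)-tert-butylsulfinyl]-2-[4-methoxy-2,6-bis(methoxymethoxy)phenyl]piperidine | CC(C)(C)[S@](=O)N1CCCC[C@@H]1c1c(OCOC)cc(OC)cc1OCOC
F9 | step 8 | tert-butyl (R)-2-(3-formyl-2,6-dihydroxy-4-methoxyphenyl)piperidine-1-carboxylate | COc1cc(O)c([C@H]2CCCCN2C(=O)OC(C)(C)C)c(O)c1C=O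
F10 | step 8 | tert-butyl (2R)-2-[2,6-dihydroxy-3-(1-hydroxy-3-phenylprop-2-yn-1-yl)-4-methoxyphenyl]piperidine-1-carboxylate (both epimers at the carbinol carbon) | COc1cc(O)c([C@H]2CCCCN2C(=O)OC(C)(C)C)c(O)c1C(O)C#Cc1ccccc1
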